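## The problem

Galbinic acid (38) is a depsidone. Rings A and B are joined twice, by a diaryl ether oxygen and by an aryl ester, which together close a seven-membered ring, and ring B also carries a fused five-membered hydroxy lactone. Ring B has no hydrogen: round the ring stand the acetoxymethyl carbon, the free phenol, the lactone carbonyl carbon, the lactol carbon, the ether oxygen and the ester oxygen. It therefore has to be built with all six substituents in place and cannot be dressed by aromatic substitution. The only stereocentre is the (S)-lactol carbon, an O,O-acetal that can open to a formyl acid. Nothing else in the molecule can control it, so it must be set by a catalyst, carried as a mixed acetal and unveiled last without breaking a bond to that carbon. The benzylic acetate sits between two oxygenated carbons: once an ortho phenol is free it gives a quinone methide with base, and it ionizes under strong Lewis acids. The depsidone ester, the ring A aldehyde and the lactol limit the late chemistry to neutral or weakly acidic conditions, and the diaryl ether has four ortho substituents. The enabling feature is that four contiguous ring B carbons carry oxygen, CH2O, oxygen, oxygen. That is the pattern a 3-alkoxy-4-alkylcyclobutenedione delivers after addition to one carbonyl, and the remaining two carbons (lactone carbonyl and lactol carbon) can come in as an alkene for a thermal ring expansion.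

## Retrosynthesis

**38 from 37.** The last cut is the benzyl–oxygen bond of a 3,4-dimethoxybenzyl acetal on the lactol oxygen. DDQ breaks only that bond, under buffered neutral conditions, so the (S)-configuration of 37 passes to 38. Acidic or hydrogenolytic unmasking was set aside because it would ionize the acetal carbon or attack the benzylic acetate and the aldehyde.

**37 from 36.** The seven-membered ring is opened at the ester C(=O)–O bond. Closing the ester last, on the ether, fixes the regiochemistry. The opposite order would put an acyl group on one of two adjacent ring B oxygens, where it migrates under base. The forward step must be a base-free carbodiimide lactonization, because 36 has a free phenol beside the acetoxymethyl group.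

**36 from 35.** The bond between the lactol carbon and the dimethoxybenzyl oxygen is cut. Lactol 35 racemizes through its open formyl acid, so a chiral phosphoric acid can in principle funnel all of it into one acetal. The seco acid 35 is used so that the lactol is masked before the lactonization.

**35 from 34, 33 and 32.** All five allyl groups of 34 (two ethers on ring B, one on ring A, two esters) fall in one neutral palladium step, and the formyl acid so freed closes to the lactol. The acetate is installed before this, on 33, when no phenol is free, so no selectivity between hydroxyl groups is needed. Alcohol 33 comes from the 4-methoxybenzyl ether 32 with DDQ.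

**32 from 24 and 30.** The diaryl ether bond from the ring B oxygen to ring A is cut. Phenol 24 displaces a fluoride flanked by formyl and ester groups in 30. Under base 24 is the open formyl carboxylate, so the phenoxide has no benzylic leaving group beside it, and the carboxylate is allylated in the same flask. Fluoride 30 comes from 25 through acetal 26 and ester 28.

**24 from 22, 21, 20 and 19.** The lactone carbon is brought to the acid level before ring A arrives, since the ring A aldehyde would not survive chlorite. The benzoate on the future ether oxygen falls in the same flask. Phenol 19 is capped as allyl ether 20, desilylated to 21 and oxidized to 22.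

**19 from 16.** This is the key cut: the bond between the phenol carbon and the carbon that becomes the lactone-bearing carbon. The cyclobutenone 16 carries every ring B substituent and three different oxygens (benzoate, allyl ether, ketone), and its two side-chain carbons are at different oxidation levels, so the later lactone can form only one way round.

**16 from 13 and 7.** The bond from the alkenyl carbon to the ring is cut. The alkenyllithium from 13 must add to the carbonyl of 7 that is not the vinylogous ester carbonyl, and the alkoxide must be acylated cold.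

**Choice of oxygen groups.** An isopropyl ether, the usual squarate choice, would need BCl3 later, which the 2,6-dioxygenated benzylic C–O bond does not tolerate. Allyl is used instead. The quaternary oxygen then needs a different group that a hindered alkoxide accepts at low temperature, hence benzoate.

**7 from 2 and 4; 13 from 8.** Dione 7 comes from diallyl squarate 2 (from squaric acid 1) and stannane 4 (from 3). Iodide 13 comes from alkyne 8 through 10 and 12 by hydroxymethylation, hydroxyl-directed trans-hydroalumination–iodination and silylation.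

## Roads not taken

**Alternative 1:** The cut is the bond from the lactol carbon to the lactone ring oxygen, made on a finished depsidone. A chiral phosphoric acid would ionize the bis(4-methoxybenzyl) acetal of tert-butyl ester A1; the ester carbonyl oxygen captures the oxocarbenium ion, isobutene leaves, and tris(4-methoxybenzyl)-protected galbinic acid A2 results.
- Merits: the stereocentre arises by choice between two enantiotopic alkoxy groups, with no free lactol and no racemic background through ring opening. It is one operation shorter at the end than the chosen route.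
- Weak points: it says nothing about how hexasubstituted ring B is made. A1 needs a tert-butyl ester and a dibenzylic acetal next to a benzylic acetate on a complete depsidone. The 4-methoxybenzyl ethers must survive the whole assembly.
- Comparison: for the stereocentre alone this road is as good or better. The chosen plan sets against it a regiodefined construction of ring B, and it borrows the same acid-catalysed acetal chemistry for step 20.

**Alternative 2:** The cut runs through ring A: pyrone A3 and aryloxypropiolate A4, already carrying ring B and the (S)-acetal, would give diaryl ether A5 by Diels–Alder addition and loss of CO2.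
- Merits: the ether oxygen is on ring B before ring A exists, so no hindered substitution at a tetra-ortho-substituted ether is needed. On that bond it is clearly better than the chosen route.
- Weak points: the ynol ether ester of a hindered phenol must be made. A 3-formylpyrone is a poor and sensitive diene, and regiochemistry rests on polarization alone. The required heat meets allyl aryl ethers (Claisen rearrangement) and a stereocentre set many steps earlier. Ring B again has to come from elsewhere.
- Comparison: the chosen plan accepts the hindered ether formation in return for a late stereocentre and a secure ring B.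

**Alternative 3:** The cut is the ring B bond between the carboxyl-bearing and acetal-bearing carbons. Base would cyclize diketo-dioxinone A6 by aldol condensation and aromatize it to salicylate acetonide A7, with ring A already attached through the ether.
- Merits: carboxyl carbon and phenol arrive together at the right oxidation level, so no carbinol oxidation is needed, and the ether is formed on an aliphatic carbon. In both respects it is better than the chosen route.
- Weak points: A7 carries a methyl group where the acetoxymethyl group must stand, so a late benzylic oxidation is required. A6 is an enolizable tricarbonyl with an α-aryloxy ketone and several possible aldol modes. The stereocentre is not addressed.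
- Comparison: the chosen plan brings the CH2O carbon in at the right level from the start and has no ambiguity of ring closure.

Key step: step 8

Assumption: the lactol carbon of 38 can epimerize through the open formyl acid, so it is taken as configurationally defined only in neutral media and is set free in the last step alone. The facial sense of the catalyst in step 20 is to be confirmed on the product.

## Route

Step 1
Reactants: 1 squaric acid
Product: 2 3,4-bis(allyloxy)cyclobut-3-ene-1,2-dione (diallyl squarate)
Conditions: allyl alcohol (excess), toluene, reflux, Dean–Stark trap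
Reagents that add atoms: allyl alcohol, C=CCO
Why: Azeotropic Fischer-type esterification of the vinylogous diacid, as used for other dialkyl squarates.

Step 2
Reactants: 3 tributyl(iodomethyl)stannane
Product: 4 tributyl{[(4-methoxybenzyl)oxy]methyl}stannane
Conditions: NaH, 4-methoxybenzyl alcohol, THF/DMF, 0 °C to rt
Reagents that add atoms: 4-methoxybenzyl alcohol, COc1ccc(CO)cc1
Why: Williamson etherification of a primary iodide by the sodium alkoxide; the standard access to alkoxymethylstannanes.

Step 3
Reactants: 4 tributyl{[(4-methoxybenzyl)oxy]methyl}stannane, 2 diallyl squarate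
Product: 7 3-(allyloxy)-4-{[(4-methoxybenzyl)oxy]methyl}cyclobut-3-ene-1,2-dione, via organolithium 5 (not isolated), via lithium alkoxide 6 (not isolated)
Conditions: n-BuLi, THF, −78 °C; then 2, THF, −78 °C; (CF3CO)2O, −78 °C to rt; aq. NaHCO3
Reagents that add atoms: water, O
Why: Tin–lithium exchange gives the alkoxymethyllithium, which adds 1,2 to one squarate carbonyl. Trifluoroacetylation and ionization of the adduct, then hydrolysis of the oxocarbenium ion with loss of one allyloxy group, give the 3-alkoxy-4-alkyl dione, the known squarate-to-cyclobutenedione sequence.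

Step 4
Reactants: 8 3,3-diethoxyprop-1-yne
Product: 10 4,4-diethoxybut-2-yn-1-ol, via lithium acetylide 9 (not isolated)
Conditions: n-BuLi, THF, −78 °C; (CH2O)n, −78 °C to rt; aq. NH4Cl
Reagents that add atoms: formaldehyde (as paraformaldehyde), C=O
Why: Hydroxymethylation of a lithium acetylide; the acetal is inert to the base.

Step 5
Reactants: 10 4,4-diethoxybut-2-yn-1-ol
Product: 12 (Z)-4,4-diethoxy-3-iodobut-2-en-1-ol, via vinylalanate 11 (not isolated)
Conditions: NaAlH2(OCH2CH2OCH3)2, THF, 0 °C; EtOAc; I2, THF, −78 to 0 °C; aq. Na2S2O3, aq. KNaC4H4O6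
Reagents that add atoms: iodine, II
Why: Hydroxyl-directed trans-hydroalumination puts aluminium on the carbon remote from the hydroxyl, the one bearing the acetal, and iodination with retention gives the iodide cis to the CH2OH group. Low temperature keeps the alanate from expelling ethoxide to an allene.

Step 6
Reactants: 12 (Z)-4,4-diethoxy-3-iodobut-2-en-1-ol
Product: 13 (Z)-tert-butyl[(4,4-diethoxy-3-iodobut-2-en-1-yl)oxy]dimethylsilane
Conditions: t-BuMe2SiCl, imidazole, CH2Cl2, 0 °C to rt
Reagents that add atoms: tert-butyldimethylsilyl chloride, CC(C)(C)[Si](C)(C)Cl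
Why: Routine silylation of a primary alcohol under non-acidic conditions that leave the acetal untouched.

Step 7
Reactants: 13 (Z)-tert-butyl[(4,4-diethoxy-3-iodobut-2-en-1-yl)oxy]dimethylsilane, 7 3-(allyloxy)-4-{[(4-methoxybenzyl)oxy]methyl}cyclobut-3-ene-1,2-dione
Product: 16 racemic 2-(allyloxy)-1-[(E)-4-(tert-butyldimethylsilyloxy)-1,1-diethoxybut-2-en-2-yl]-3-{[(4-methoxybenzyl)oxy]methyl}-4-oxocyclobut-2-en-1-yl benzoate (silyloxymethyl group cis to the ring carbon), via vinyllithium 14 (not isolated), via lithium alkoxide 15 (not isolated)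
Conditions: t-BuLi (2 equiv), Et2O, −78 °C; 7, THF, −78 °C; PhCOCl, −78 to −30 °C
Reagents that add atoms: benzoyl chloride, O=C(Cl)c1ccccc1
Why: Iodine–lithium exchange with retention gives an acetal-chelated 2-lithio enal acetal. It adds to the ketone-like carbonyl next to the alkoxy-bearing carbon and not to the vinylogous ester carbonyl, the known regiochemistry for 3-alkoxy-4-alkylcyclobutenediones. The hindered tertiary alkoxide is then O-acylated cold, which is faster than any alkylation.

Step 8
Reactants: 16 racemic 4-alkenyl-4-benzoyloxycyclobutenone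
Product: 19 2-(allyloxy)-5-{[(tert-butyldimethylsilyl)oxy]methyl}-6-(diethoxymethyl)-4-hydroxy-3-{[(4-methoxybenzyl)oxy]methyl}phenyl benzoate, via dienylketene 17 (not isolated), via cyclohexadienone 18 (not isolated)
Conditions: toluene (0.02 M, degassed), 100 °C
Reagents that add atoms: none
Why: Heating opens the cyclobutenone by conrotatory 4π electrocyclic cleavage of the bond between the carbonyl carbon and the quaternary carbon to give dienylketene 17; the benzoyloxy group, a lone-pair donor, turns outward and so places the alkenyl arm beside the ketene. A six-electron disrotatory electrocyclization then joins the ketene carbon to the alkene terminus (future phenol carbon to future lactone-bearing carbon) and closes ring B as cyclohexadienone 18, which enolizes to phenol 19. The closest known reaction type is the thermal ring expansion of 4-alkenyl- and 4-aryl-cyclobutenones bearing a 4-hydroxy, 4-alkoxy or 4-silyloxy group, made from squaric esters, to hydroquinones and their mono-protected forms. The one ring formed is closed in the 6π electrocyclic mode from a triene whose one terminus is a ketene. No stereocentre is created: the quaternary centre of 16 and the sp3 carbon of 18 both end as aromatic carbons. The step needs torquoselectivity, which the oxygen substituent on the quaternary carbon secures. It also needs closure to outrun Claisen rearrangement or ketene [2+2] addition of the allyl ether, which the moderate temperature secures together with the fast closure of a ketene terminus that has no inward substituent to clash with the inward silyloxymethyl group. The substitution pattern of 19 is fixed by the connectivity of 16, so no regiochemical choice arises here.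

Step 9
Reactants: 19 phenol from the ring expansion
Product: 20 2,4-bis(allyloxy)-5-{[(tert-butyldimethylsilyl)oxy]methyl}-6-(diethoxymethyl)-3-{[(4-methoxybenzyl)oxy]methyl}phenyl benzoate
Conditions: allyl alcohol, PPh3, diisopropyl azodicarboxylate, THF, 0 °C to rt
Reagents that add atoms: allyl alcohol, C=CCO
Why: Mitsunobu etherification of the phenol with a primary alcohol; no free phenoxide is present, so the aryl benzoate cannot be cleaved or transferred.

Step 10
Reactants: 20 bis(allyl ether) silyl ether
Product: 21 2,4-bis(allyloxy)-6-(diethoxymethyl)-5-(hydroxymethyl)-3-{[(4-methoxybenzyl)oxy]methyl}phenyl benzoate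
Conditions: Bu4NF, AcOH, THF, 0 °C to rt
Reagents that add atoms: none
Why: Buffered fluoride desilylation spares the aryl benzoate and keeps the medium non-acidic, so the new alcohol does not close onto the neighbouring acetal.

Step 11
Reactants: 21 benzylic alcohol
Product: 22 2,4-bis(allyloxy)-6-(diethoxymethyl)-5-formyl-3-{[(4-methoxybenzyl)oxy]methyl}phenyl benzoate
Conditions: Dess–Martin periodinane, NaHCO3, CH2Cl2, 0 °C to rt
Reagents that add atoms: none
Why: Dess–Martin oxidation of a primary benzylic alcohol; the bicarbonate buffer protects the acetal from the acetic acid released.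

Step 12
Reactants: 22 aldehyde acetal
Product: 24 racemic 5,7-bis(allyloxy)-3,4-dihydroxy-6-{[(4-methoxybenzyl)oxy]methyl}-2-benzofuran-1(3H)-one, via carboxylic acid 23 (not isolated)
Conditions: NaClO2, NaH2PO4, 2-methyl-2-butene, t-BuOH/H2O, 0 °C to rt; NaOH, THF/MeOH/H2O, rt; then 1 M HCl, THF, 40 °C
Reagents that add atoms: sodium chlorite, [Na+].[O-]Cl=O; water, O
Why: Pinnick oxidation takes only the free aldehyde, because the acetal stands on a ring position with acceptor groups ortho and no donor ortho or para and so hydrolyses slowly at the buffer pH. Saponification then removes the benzoate, and acidification lets the acid, now helped by the ortho phenol, cleave its neighbouring acetal and close to the lactol.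

Step 13
Reactants: 25 2,6-difluoro-4-methylbenzaldehyde
Product: 26 2-(dimethoxymethyl)-1,3-difluoro-5-methylbenzene
Conditions: HC(OCH3)3, CH3OH, p-toluenesulfonic acid (cat.), rt
Reagents that add atoms: trimethyl orthoformate, COC(OC)OC
Why: Routine acetalization; it protects the aldehyde from the organolithium and makes the two ring hydrogens equivalent.

Step 14
Reactants: 26 2-(dimethoxymethyl)-1,3-difluoro-5-methylbenzene
Product: 28 allyl 3-(dimethoxymethyl)-2,4-difluoro-6-methylbenzoate, via aryllithium 27 (not isolated)
Conditions: s-BuLi, THF, −78 °C; ClCO2CH2CH=CH2, −78 °C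
Reagents that add atoms: allyl chloroformate, C=CCOC(Cl)=O
Why: Fluorine-directed ortho-lithiation at one of two equivalent positions, so no regiochemical question arises; the ortho-fluoroaryllithium is kept cold and acylated by the chloroformate.

Step 15
Reactants: 28 allyl 3-(dimethoxymethyl)-2,4-difluoro-6-methylbenzoate
Product: 30 allyl 4-(allyloxy)-2-fluoro-3-formyl-6-methylbenzoate, via acetal ester 29 (not isolated)
Conditions: NaH, allyl alcohol, DMF, 50 °C; then 1 M HCl, THF, rt
Reagents that add atoms: allyl alcohol, C=CCO; water, O
Why: Nucleophilic aromatic substitution by allyloxide at the fluoride para to the ester; the other fluoride is shielded on both sides by the ester and the dimethoxymethyl group. Ester exchange with allyloxide is degenerate, and acid then frees the aldehyde.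

Step 16
Reactants: 24 phenol lactol, 30 allyl 4-(allyloxy)-2-fluoro-3-formyl-6-methylbenzoate
Product: 32 allyl 2,4-bis(allyloxy)-5-{3-(allyloxy)-6-[(allyloxy)carbonyl]-2-formyl-5-methylphenoxy}-6-formyl-3-{[(4-methoxybenzyl)oxy]methyl}benzoate, via caesium carboxylate 31 (not isolated)
Conditions: Cs2CO3, DMF, 70 °C; then allyl bromide, rt
Reagents that add atoms: allyl bromide, C=CCBr
Why: Base opens the lactol to the formyl carboxylate, and the phenoxide displaces the fluoride activated by an ortho formyl and an ortho ester group (addition–elimination). Alkylation of the carboxylate then gives the normal allyl ester, as known for salts of 2-formylbenzoic acids.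

Step 17
Reactants: 32 diaryl ether
Product: 33 allyl 2,4-bis(allyloxy)-5-{3-(allyloxy)-6-[(allyloxy)carbonyl]-2-formyl-5-methylphenoxy}-6-formyl-3-(hydroxymethyl)benzoate
Conditions: DDQ, CH2Cl2/pH 7 phosphate buffer, 0 °C to rt
Reagents that add atoms: none
Why: Oxidative cleavage of a 4-methoxybenzyl alkyl ether; allyl groups, esters and aldehydes are inert, and limiting the oxidant avoids further oxidation of the benzylic alcohol.

Step 18
Reactants: 33 benzylic alcohol
Product: 34 allyl 3-(acetoxymethyl)-2,4-bis(allyloxy)-5-{3-(allyloxy)-6-[(allyloxy)carbonyl]-2-formyl-5-methylphenoxy}-6-formylbenzoate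
Conditions: Ac2O, pyridine, 4-(dimethylamino)pyridine (cat.), CH2Cl2, 0 °C to rt
Reagents that add atoms: acetic anhydride, CC(=O)OC(C)=O
Why: Routine acetylation of the only free hydroxyl group; the acetate goes in while every phenol is still capped.

Step 19
Reactants: 34 penta-allyl acetate
Product: 35 racemic 2-{[6-(acetoxymethyl)-3,5,7-trihydroxy-1-oxo-1,3-dihydro-2-benzofuran-4-yl]oxy}-3-formyl-4-hydroxy-6-methylbenzoic acid
Conditions: Pd(PPh3)4 (cat.), N-methylaniline, THF, rt
Reagents that add atoms: none
Why: Tsuji–Trost-type cleavage of aryl allyl ethers and allyl esters by zerovalent palladium, with the aniline as allyl acceptor. The medium stays too weakly basic to form a phenoxide beside the benzylic acetate, and the freed ring B formyl acid closes to the lactol by itself.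

Step 20
Reactants: 35 racemic seco acid lactol
Product: 36 2-{[(3S)-6-(acetoxymethyl)-3-[(3,4-dimethoxybenzyl)oxy]-5,7-dihydroxy-1-oxo-1,3-dihydro-2-benzofuran-4-yl]oxy}-3-formyl-4-hydroxy-6-methylbenzoic acid
Conditions: 3,3'-bis(2,4,6-triisopropylphenyl)-1,1'-binaphthalene-2,2'-diyl hydrogen phosphate (10 mol %, the enantiomer that gives the (3S)-acetal), 3,4-dimethoxybenzyl alcohol, 5 Å molecular sieves, CH2Cl2/THF, −20 °C to rt
Reagents that add atoms: 3,4-dimethoxybenzyl alcohol, COc1ccc(CO)cc1OC
Why: Proposed new method: the lactol equilibrates with its open formyl acid and so racemizes; the alcohol adds to the aldehyde, the chiral acid ionizes the hemiacetal to an oxocarbenium phosphate ion pair, and the neighbouring carboxyl group, held by the phosphate, closes on one face to the (S)-pseudoester, which the weak acid does not re-ionize, so the outcome should be kinetic. The closest known reaction types are chiral phosphoric acid-catalysed enantioselective acetalization and transacetalization at O,O-acetal carbons and the classical acid-catalysed pseudoesterification of 3-hydroxyphthalides.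

Step 21
Reactants: 36 (S)-acetal seco acid
Product: 37 galbinic acid (S)-O-(3,4-dimethoxybenzyl) acetal
Conditions: N,N'-dicyclohexylcarbodiimide, CH2Cl2/THF (0.002 M), rt
Reagents that add atoms: none
Why: Carbodiimide lactonization of a 2-(2-hydroxyaryloxy)benzoic acid, the classical depsidone ring closure. Only the phenol ortho to the ether can reach the activated acid, and the absence of base protects the benzylic acetate and the acetal.

Step 22
Reactants: 37 protected galbinic acid
Product: 38 galbinic acid
Conditions: DDQ, CH2Cl2/pH 7 phosphate buffer, 0 °C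
Reagents that add atoms: none
Why: DDQ removes hydride from the electron-rich benzylic CH2 and water cleaves the resulting oxocarbenium ion. Only the benzyl–oxygen bond breaks, so the lactol is set free with its (S)-configuration, while the two chelated, electron-poor phenols should resist the oxidant.

## Compound list

1 | squaric acid (3,4-dihydroxycyclobut-3-ene-1,2-dione) | OC1=C(O)C(=O)C1=O | starting material
2 | 3,4-bis(allyloxy)cyclobut-3-ene-1,2-dione | C=CCOC1=C(OCC=C)C(=O)C1=O | intermediate
3 | tributyl(iodomethyl)stannane | CCCC[Sn](CCCC)(CCCC)CI | starting material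
4 | tributyl{[(4-methoxybenzyl)oxy]methyl}stannane | CCCC[Sn](CCCC)(CCCC)COCc1ccc(OC)cc1 | intermediate
5 | {[(4-methoxybenzyl)oxy]methyl}lithium | [Li]COCc1ccc(OC)cc1 | intermediate (not isolated)
6 | lithium alkoxide of 2,3-bis(allyloxy)-4-hydroxy-4-{[(4-methoxybenzyl)oxy]methyl}cyclobut-2-en-1-one | [Li]OC1(COCc2ccc(OC)cc2)C(=O)C(OCC=C)=C1OCC=C | intermediate (not isolated)
7 | 3-(allyloxy)-4-{[(4-methoxybenzyl)oxy]methyl}cyclobut-3-ene-1,2-dione | O=C1C(=O)C(OCC=C)=C1COCc1ccc(OC)cc1 | intermediate
8 | 3,3-diethoxyprop-1-yne | C#CC(OCC)OCC | starting material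
9 | lithium 3,3-diethoxyprop-1-yn-1-ide | [Li]C#CC(OCC)OCC | intermediate (not isolated)
10 | 4,4-diethoxybut-2-yn-1-ol | OCC#CC(OCC)OCC | intermediate
11 | sodium cyclic alkoxy(vinyl)bis(2-methoxyethoxy)aluminate from 10 | [Na+].CCOC(OCC)C1=CCO[Al-]1(OCCOC)OCCOC | intermediate (not isolated)
12 | (Z)-4,4-diethoxy-3-iodobut-2-en-1-ol | OC/C=C(\I)C(OCC)OCC | intermediate
13 | (Z)-tert-butyl[(4,4-diethoxy-3-iodobut-2-en-1-yl)oxy]dimethylsilane | CC(C)(C)[Si](C)(C)OC/C=C(\I)C(OCC)OCC | intermediate
14 | [(E)-4-(tert-butyldimethylsilyloxy)-1,1-diethoxybut-2-en-2-yl]lithium | CC(C)(C)[Si](C)(C)OC/C=C(\[Li])C(OCC)OCC | intermediate (not isolated)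
15 | lithium alkoxide of racemic 4-alkenyl-3-(allyloxy)-4-hydroxy-2-{[(4-methoxybenzyl)oxy]methyl}cyclobut-2-en-1-one | [Li]OC1(C(=O)C(COCc2ccc(OC)cc2)=C1OCC=C)/C(C(OCC)OCC)=C\CO[Si](C)(C)C(C)(C)C | intermediate (not isolated)
16 | racemic 2-(allyloxy)-1-[(E)-4-(tert-butyldimethylsilyloxy)-1,1-diethoxybut-2-en-2-yl]-3-{[(4-methoxybenzyl)oxy]methyl}-4-oxocyclobut-2-en-1-yl benzoate | O=C1C(COCc2ccc(OC)cc2)=C(OCC=C)C1(OC(=O)c2ccccc2)/C(C(OCC)OCC)=C\CO[Si](C)(C)C(C)(C)C | intermediate
17 | dienylketene from ring opening of 16 (alkenyl arm cis to the ketene) | O=C=C(COCc1ccc(OC)cc1)/C(OCC=C)=C(OC(=O)c1ccccc1)\C(C(OCC)OCC)=C/CO[Si](C)(C)C(C)(C)C | intermediate (not isolated)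
18 | racemic cyclohexa-2,4-dienone from electrocyclization of 17 | O=C1C(COCc2ccc(OC)cc2)=C(OCC=C)C(OC(=O)c2ccccc2)=C(C(OCC)OCC)C1CO[Si](C)(C)C(C)(C)C | intermediate (not isolated)
19 | 2-(allyloxy)-5-{[(tert-butyldimethylsilyl)oxy]methyl}-6-(diethoxymethyl)-4-hydroxy-3-{[(4-methoxybenzyl)oxy]methyl}phenyl benzoate | Oc1c(COCc2ccc(OC)cc2)c(OCC=C)c(OC(=O)c2ccccc2)c(C(OCC)OCC)c1CO[Si](C)(C)C(C)(C)C | intermediate
20 | 2,4-bis(allyloxy)-5-{[(tert-butyldimethylsilyl)oxy]methyl}-6-(diethoxymethyl)-3-{[(4-methoxybenzyl)oxy]methyl}phenyl benzoate | C=CCOc1c(COCc2ccc(OC)cc2)c(OCC=C)c(OC(=O)c2ccccc2)c(C(OCC)OCC)c1CO[Si](C)(C)C(C)(C)C | intermediate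
21 | 2,4-bis(allyloxy)-6-(diethoxymethyl)-5-(hydroxymethyl)-3-{[(4-methoxybenzyl)oxy]methyl}phenyl benzoate | C=CCOc1c(COCc2ccc(OC)cc2)c(OCC=C)c(OC(=O)c2ccccc2)c(C(OCC)OCC)c1CO | intermediate
22 | 2,4-bis(allyloxy)-6-(diethoxymethyl)-5-formyl-3-{[(4-methoxybenzyl)oxy]methyl}phenyl benzoate | C=CCOc1c(COCc2ccc(OC)cc2)c(OCC=C)c(OC(=O)c2ccccc2)c(C(OCC)OCC)c1C=O | intermediate
23 | 2,4-bis(allyloxy)-5-(benzoyloxy)-6-(diethoxymethyl)-3-{[(4-methoxybenzyl)oxy]methyl}benzoic acid | C=CCOc1c(COCc2ccc(OC)cc2)c(OCC=C)c(OC(=O)c2ccccc2)c(C(OCC)OCC)c1C(O)=O | intermediate (not isolated)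
24 | racemic 5,7-bis(allyloxy)-3,4-dihydroxy-6-{[(4-methoxybenzyl)oxy]methyl}-2-benzofuran-1(3H)-one | C=CCOc1c(COCc2ccc(OC)cc2)c(OCC=C)c(O)c2C(O)OC(=O)c12 | intermediate
25 | 2,6-difluoro-4-methylbenzaldehyde | Cc1cc(F)c(C=O)c(F)c1 | starting material
26 | 2-(dimethoxymethyl)-1,3-difluoro-5-methylbenzene | Cc1cc(F)c(C(OC)OC)c(F)c1 | intermediate
27 | [3-(dimethoxymethyl)-2,4-difluoro-6-methylphenyl]lithium | [Li]c1c(C)cc(F)c(C(OC)OC)c1F | intermediate (not isolated)
28 | allyl 3-(dimethoxymethyl)-2,4-difluoro-6-methylbenzoate | C=CCOC(=O)c1c(C)cc(F)c(C(OC)OC)c1F | intermediate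
29 | allyl 4-(allyloxy)-3-(dimethoxymethyl)-2-fluoro-6-methylbenzoate | C=CCOC(=O)c1c(C)cc(OCC=C)c(C(OC)OC)c1F | intermediate (not isolated)
30 | allyl 4-(allyloxy)-2-fluoro-3-formyl-6-methylbenzoate | C=CCOC(=O)c1c(C)cc(OCC=C)c(C=O)c1F | intermediate
31 | caesium 2,4-bis(allyloxy)-5-{3-(allyloxy)-6-[(allyloxy)carbonyl]-2-formyl-5-methylphenoxy}-6-formyl-3-{[(4-methoxybenzyl)oxy]methyl}benzoate | [Cs+].[O-]C(=O)c1c(OCC=C)c(COCc2ccc(OC)cc2)c(OCC=C)c(Oc2c(C=O)c(OCC=C)cc(C)c2C(=O)OCC=C)c1C=O | intermediate (not isolated)
32 | allyl 2,4-bis(allyloxy)-5-{3-(allyloxy)-6-[(allyloxy)carbonyl]-2-formyl-5-methylphenoxy}-6-formyl-3-{[(4-methoxybenzyl)oxy]methyl}benzoate | C=CCOC(=O)c1c(OCC=C)c(COCc2ccc(OC)cc2)c(OCC=C)c(Oc2c(C=O)c(OCC=C)cc(C)c2C(=O)OCC=C)c1C=O | intermediate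
33 | allyl 2,4-bis(allyloxy)-5-{3-(allyloxy)-6-[(allyloxy)carbonyl]-2-formyl-5-methylphenoxy}-6-formyl-3-(hydroxymethyl)benzoate | C=CCOC(=O)c1c(OCC=C)c(CO)c(OCC=C)c(Oc2c(C=O)c(OCC=C)cc(C)c2C(=O)OCC=C)c1C=O | intermediate
34 | allyl 3-(acetoxymethyl)-2,4-bis(allyloxy)-5-{3-(allyloxy)-6-[(allyloxy)carbonyl]-2-formyl-5-methylphenoxy}-6-formylbenzoate | C=CCOC(=O)c1c(OCC=C)c(COC(C)=O)c(OCC=C)c(Oc2c(C=O)c(OCC=C)cc(C)c2C(=O)OCC=C)c1C=O | intermediate
35 | racemic 2-{[6-(acetoxymethyl)-3,5,7-trihydroxy-1-oxo-1,3-dihydro-2-benzofuran-4-yl]oxy}-3-formyl-4-hydroxy-6-methylbenzoic acid | CC(=O)OCc1c(O)c2c(c(Oc3c(C=O)c(O)cc(C)c3C(O)=O)c1O)C(O)OC2=O | intermediate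
36 | 2-{[(3S)-6-(acetoxymethyl)-3-[(3,4-dimethoxybenzyl)oxy]-5,7-dihydroxy-1-oxo-1,3-dihydro-2-benzofuran-4-yl]oxy}-3-formyl-4-hydroxy-6-methylbenzoic acid | CC(=O)OCc1c(O)c2c(c(Oc3c(C=O)c(O)cc(C)c3C(O)=O)c1O)[C@@H](OCc1ccc(OC)c(OC)c1)OC2=O | intermediate
37 | galbinic acid (S)-O-(3,4-dimethoxybenzyl) acetal | CC(=O)OCc1c(O)c2c(c3c1OC(=O)c1c(C)cc(O)c(C=O)c1O3)[C@@H](OCc1ccc(OC)c(OC)c1)OC2=O | intermediate
38 | galbinic acid, (S)-lactol | CC(=O)OCc1c(O)c2c(c3c1OC(=O)c1c(C)cc(O)c(C=O)c1O3)[C@@H](O)OC2=O | target

## Step count and least certain steps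

Total: 22 steps. Longest linear sequence: 16 steps (steps 4 to 12 and 16 to 22, from 8). The side branches are steps 1 to 3 (dione 7) and steps 13 to 15 (ring A fluoride 30).

**Step 20 (Proposed new method).** The most likely failures are poor facial selectivity in the closure of the ion pair and erosion of the ratio by slow re-ionization of the product; the free ring A carboxylic acid may also catalyse an unselective background reaction. Fallback by known chemistry, from 35 back to 36: acetalize with 3,4-dimethoxybenzyl alcohol and the achiral acid (PhO)2P(O)OH to give the racemic acetal F1. Separate F1 by preparative chromatography on a chiral stationary phase into 36 and its (3R)-enantiomer F2. Return F2 to F1 by warming with the same achiral acid and the alcohol (ionization and recombination at the acetal carbon) and recycle it.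

**Step 8 (key step).** The benzoyloxy group may not rotate outward as cleanly as a hydroxy or silyloxy group, and the tertiary allylic benzoate may fragment or migrate before the ring opens; slow closure against the inward silyloxymethyl group would let the ketene go astray. Fallback, from 13 and 7 (through alkoxide 15) back to 20: trap the alkoxide with Et3SiOSO2CF3 to give the 4-triethylsilyloxy cyclobutenone F3, the closest analogue of the known substrates. Heat it to the mono-silylated hydroquinone F4, cap the free phenol by the Mitsunobu reaction to give allyl ether F5, and cleave the aryl silyl ether alone with K2CO3/CH3OH to give phenol F6. Benzoylation of F6 with PhCOCl/pyridine gives 20.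

**Step 16.** The phenoxide of 24 is conjugated with its ortho formyl group and must attack a fluoride flanked on both sides, so slow substitution with competing attack of the phenoxide on the allyl ester is the likely failure. Fallback, from 22 (through acid 23) back to 32: saponify 23 without the acid treatment and keep the acetal, giving the hydroxy acid F7, whose phenoxide is unconjugated and more nucleophilic. Couple F7 with 30 and allylate the carboxylate as before to give acetal diaryl ether F8, then hydrolyse the acetal of F8 with aqueous acid to 32.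

**Step 22.** Oxidation of the two free phenols by DDQ may compete with the slow cleavage of an acetal whose oxygen is electron-poor, and the liberated lactol may epimerize if the medium turns acidic. Fallback, from 37 back to 38: silylate both phenols with Et3SiCl/imidazole to give bis(triethylsilyl) ether F9, cleave the dimethoxybenzyl group with DDQ to give the silylated lactol F10, and remove the silyl groups with pyridine-buffered HF·pyridine to give 38.

## Further compounds

F1 | step 20 | racemic 2-{[6-(acetoxymethyl)-3-[(3,4-dimethoxybenzyl)oxy]-5,7-dihydroxy-1-oxo-1,3-dihydro-2-benzofuran-4-yl]oxy}-3-formyl-4-hydroxy-6-methylbenzoic acid | CC(=O)OCc1c(O)c2c(c(Oc3c(C=O)c(O)cc(C)c3C(O)=O)c1O)C(OCc1ccc(OC)c(OC)c1)OC2=O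
F2 | step 20 | (3R)-enantiomer of 36 | CC(=O)OCc1c(O)c2c(c(Oc3c(C=O)c(O)cc(C)c3C(O)=O)c1O)[C@H](OCc1ccc(OC)c(OC)c1)OC2=O
F3 | step 8 | racemic 3-(allyloxy)-4-[(E)-4-(tert-butyldimethylsilyloxy)-1,1-diethoxybut-2-en-2-yl]-2-{[(4-methoxybenzyl)oxy]methyl}-4-(triethylsilyloxy)cyclobut-2-en-1-one | O=C1C(COCc2ccc(OC)cc2)=C(OCC=C)C1(O[Si](CC)(CC)CC)/C(C(OCC)OCC)=C\CO[Si](C)(C)C(C)(C)C
F4 | step 8 | 3-(allyloxy)-6-{[(tert-butyldimethylsilyl)oxy]methyl}-5-(diethoxymethyl)-2-{[(4-methoxybenzyl)oxy]methyl}-4-(triethylsilyloxy)phenol | Oc1c(COCc2ccc(OC)cc2)c(OCC=C)c(O[Si](CC)(CC)CC)c(C(OCC)OCC)c1CO[Si](C)(C)C(C)(C)C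
F5 | step 8 | {2,4-bis(allyloxy)-5-{[(tert-butyldimethylsilyl)oxy]methyl}-6-(diethoxymethyl)-3-{[(4-methoxybenzyl)oxy]methyl}phenoxy}triethylsilane | C=CCOc1c(COCc2ccc(OC)cc2)c(OCC=C)c(O[Si](CC)(CC)CC)c(C(OCC)OCC)c1CO[Si](C)(C)C(C)(C)C
F6 | step 8 | 2,4-bis(allyloxy)-5-{[(tert-butyldimethylsilyl)oxy]methyl}-6-(diethoxymethyl)-3-{[(4-methoxybenzyl)oxy]methyl}phenol | C=CCOc1c(COCc2ccc(OC)cc2)c(OCC=C)c(O)c(C(OCC)OCC)c1CO[Si](C)(C)C(C)(C)C
F7 | step 16 | 2,4-bis(allyloxy)-6-(diethoxymethyl)-5-hydroxy-3-{[(4-methoxybenzyl)oxy]methyl}benzoic acid | OC(=O)c1c(OCC=C)c(COCc2ccc(OC)cc2)c(OCC=C)c(O)c1C(OCC)OCC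
F8 | step 16 | allyl 2,4-bis(allyloxy)-5-{3-(allyloxy)-6-[(allyloxy)carbonyl]-2-formyl-5-methylphenoxy}-6-(diethoxymethyl)-3-{[(4-methoxybenzyl)oxy]methyl}benzoate | C=CCOC(=O)c1c(OCC=C)c(COCc2ccc(OC)cc2)c(OCC=C)c(Oc2c(C=O)c(OCC=C)cc(C)c2C(=O)OCC=C)c1C(OCC)OCC
F9 | step 22 | bis(triethylsilyl) ether of 37 at both phenols | CC(=O)OCc1c(O[Si](CC)(CC)CC)c2c(c3c1OC(=O)c1c(C)cc(O[Si](CC)(CC)CC)c(C=O)c1O3)[C@@H](OCc1ccc(OC)c(OC)c1)OC2=O
F10 | step 22 | bis(triethylsilyl) ether of galbinic acid at both phenols, (S)-lactol | CC(=O)OCc1c(O[Si](CC)(CC)CC)c2c(c3c1OC(=O)c1c(C)cc(O[Si](CC)(CC)CC)c(C=O)c1O3)[C@@H](O)OC2=O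
A1 | alternative 1 | depsidone tert-butyl ester with bis(4-methoxybenzyl) acetal and two 4-methoxybenzyl ethers | CC(=O)OCc1c(OCc4ccc(OC)cc4)c(C(=O)OC(C)(C)C)c(C(OCc6ccc(OC)cc6)OCc7ccc(OC)cc7)c3c1OC(=O)c1c(C)cc(OCc5ccc(OC)cc5)c(C=O)c1O3
A2 | alternative 1 | galbinic acid as bis(4-methoxybenzyl) ether and (S)-4-methoxybenzyl acetal | CC(=O)OCc1c(OCc4ccc(OC)cc4)c2c(c3c1OC(=O)c1c(C)cc(OCc5ccc(OC)cc5)c(C=O)c1O3)[C@@H](OCc6ccc(OC)cc6)OC2=O
A3 | alternative 2 | 3-formyl-4-[(4-methoxybenzyl)oxy]-6-methyl-2H-pyran-2-one | Cc1cc(OCc2ccc(OC)cc2)c(C=O)c(=O)o1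
A4 | alternative 2 | allyl 3-aryloxypropiolate of the ring B (S)-acetal lactone | C=CCOC(=O)C#COc1c(OCC=C)c(CO[Si](C)(C)C(C)(C)C)c(OCc4ccc(OC)cc4)c2c1[C@@H](OCc6ccc(OC)cc6)OC2=O
A5 | alternative 2 | diaryl ether with complete ring A and (S)-acetal lactone | C=CCOC(=O)c1c(C)cc(OCc5ccc(OC)cc5)c(C=O)c1Oc1c(OCC=C)c(CO[Si](C)(C)C(C)(C)C)c(OCc4ccc(OC)cc4)c2c1[C@@H](OCc6ccc(OC)cc6)OC2=O
A6 | alternative 3 | diketo-dioxinone carrying the ring A aryloxy group | CC1(C)OC(=CC(=O)O1)C(C)C(=O)C(Oc1c(C(OC)OC)c(OCOC)cc(C)c1C(=O)OCC=C)C(=O)C(OC)OC
A7 | alternative 3 | ring B acetonide-protected salicylate with free phenol and ring A ether | CC1(C)Oc2c(C)c(O)c(Oc3c(C(OC)OC)c(OCOC)cc(C)c3C(=O)OCC=C)c(C(OC)OC)c2C(=O)O1
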